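## Retrosynthetic overview

- The target hydroquinone comes from a PMB- and methyl-masked macrolactam by one oxidative unmasking (ceric ammonium nitrate, then dithionite); the carbamate is put on just before.
- The 19-membered lactam is the only ring built (the arene is bought). It is closed last among the skeletal bonds by an intramolecular copper-catalysed N-arylation that forms the C20–N bond from an aryl bromide and a primary (2E,4Z)-dienamide.
- The seco-amide comes from Sonogashira coupling and cis-semi-reduction (C3–C4, 4Z), syn-propargylation of an enal (C6, C7) and cross-metathesis with methacrolein (C8=C9).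
- The C10–C15 array comes from two (Z)-crotylborations (C14/C15 and C10/C11) around a hydroformylation (C11) and a new enamine-catalysed asymmetric α-methoxylation that forms the C12–O bond and sets C12.

Assumption: compounds 1, 7, 12, 14 and 18 and all named reagents are bought; carbons are labelled C1–C21 in the usual ansamycin way (C1 amide carbonyl, C15 benzylic carbinol, C16–C21 arene, N on C20).

## Route

Step 1
Reactants: 1 2-hydroxy-5-methoxybenzaldehyde
Product: 2 3-bromo-2-hydroxy-5-methoxybenzaldehyde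
Conditions: Br2, NaOAc, AcOH, rt
Reagents that add atoms: bromine, BrBr
Why: Electrophilic aromatic bromination goes ortho to the phenol (the para position is blocked by OMe), placing Br on the future C20.

Step 2
Reactants: 2 3-bromo-2-hydroxy-5-methoxybenzaldehyde
Product: 3 3-bromo-2,5-dimethoxybenzaldehyde
Conditions: MeI, K2CO3, DMF, rt
Reagents that add atoms: iodomethane, CI
Why: Williamson O-methylation of the phenoxide gives the para-dimethoxyarene that later serves as the masked hydroquinone.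

Step 3
Reactants: 3 3-bromo-2,5-dimethoxybenzaldehyde
Product: 4 (1R,2S)-1-(3-bromo-2,5-dimethoxyphenyl)-2-methylbut-3-en-1-ol
Conditions: (Z)-crotyl-B(Ipc)2 [from (+)-Ipc2BOMe, (−)-α-pinene series], THF/Et2O, −78 °C; then NaOH, H2O2
Reagents that add atoms: (Z)-crotyldiisopinocampheylborane, C/C=C\CB([C@H]1C[C@H]2C[C@@H]([C@@H]1C)C2(C)C)[C@H]1C[C@H]2C[C@@H]([C@@H]1C)C2(C)C
Why: Brown crotylboration through a closed chair transition state; the Z-crotyl unit gives the syn pair and the (−)-α-pinene-derived ligands direct attack to the Re face, setting C15 as R and C14 as S.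

Step 4
Reactants: 4 (1R,2S)-1-(3-bromo-2,5-dimethoxyphenyl)-2-methylbut-3-en-1-ol
Product: 5 PMB ether of 4
Conditions: NaH, PMBCl, Bu4NI (cat.), DMF, 0 °C to rt
Reagents that add atoms: 4-methoxybenzyl chloride, COc1ccc(CCl)cc1
Why: Williamson etherification; the PMB group protects C15–OH through the chain build-up and is removed in the final oxidation.

Step 5
Reactants: 5 PMB ether of 4
Product: 6 (4S,5R)-5-(3-bromo-2,5-dimethoxyphenyl)-5-[(4-methoxyphenyl)methoxy]-4-methylpentanal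
Conditions: Rh(acac)(CO)2 (1 mol%), BIPHEPHOS (2 mol%), CO/H2 (1:1, 10 bar), toluene, 60 °C
Reagents that add atoms: carbon monoxide, [C-]#[O+]
Why: Linear-selective rhodium-catalysed hydroformylation (wide-bite-angle bisphosphite plus the allylic branch) adds C11 as the aldehyde and creates no stereocenter.

Step 6
Reactants: 7 3-chloroperoxybenzoic acid
Product: 8 methyl 3-chloroperoxybenzoate
Conditions: Me3SiCHN2, toluene/MeOH, 0 °C (used as a cold solution)
Reagents that add atoms: (trimethylsilyl)diazomethane, C[Si](C)(C)C=[N+]=[N-]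
Why: O-methylation of the acidic peracid by the diazoalkane, as in methyl esterification of carboxylic acids; the O–O bond is untouched.

Step 7
Reactants: 6 aldehyde (4S,5R); 8 methyl 3-chloroperoxybenzoate
Product: 9 (2S,4S,5R)-5-(3-bromo-2,5-dimethoxyphenyl)-2-methoxy-5-[(4-methoxyphenyl)methoxy]-4-methylpentanal
Conditions: (S)-α,α-diphenylprolinol trimethylsilyl ether (20 mol%), THF, 0 °C, dark; cold silica filtration, used at once
Reagents that add atoms: none
Why: Proposed new method: catalytic asymmetric α-methoxylation of an aldehyde by electrophilic methoxy transfer, in which the E-enamine of 6 attacks the methoxy oxygen of perester 8 (SN2 at oxygen into the O–O σ* orbital) and expels 3-chlorobenzoate, the same kind of leaving group that drives the known enamine α-benzoyloxylation with dibenzoyl peroxide; the diphenyl(silyloxy)methyl group blocks the Re face so the methoxy group arrives on the Si face and sets C12 as S, and hydrolysis of the α-methoxy iminium releases 9 and the catalyst; the closest known reactions are the prolinol-ether and tritylpyrrolidine-catalysed α-benzoyloxylation of aldehydes and alkoxy transfer from alkyl peresters to carbanions (Grignard reagents with tert-butyl perbenzoate).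

Step 8
Reactants: 9 α-methoxy aldehyde (2S,4S,5R)
Product: 10 (3S,4R,5S,7S,8R)-8-(3-bromo-2,5-dimethoxyphenyl)-5-methoxy-8-[(4-methoxyphenyl)methoxy]-3,7-dimethyloct-1-en-4-ol
Conditions: (Z)-crotyl-B(Ipc)2 [from (+)-Ipc2BOMe], THF/Et2O, −78 °C; then NaOH, H2O2
Reagents that add atoms: (Z)-crotyldiisopinocampheylborane, C/C=C\CB([C@H]1C[C@H]2C[C@@H]([C@@H]1C)C2(C)C)[C@H]1C[C@H]2C[C@@H]([C@@H]1C)C2(C)C
Why: Brown crotylboration in the matched case: Re-face attack by the reagent coincides with the Cornforth/Felkin preference of the α-methoxy aldehyde for Z-crotylboron reagents, setting C11 as R and C10 as S (C10/C11 syn, C11/C12 anti).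

Step 9
Reactants: 10 homoallylic alcohol
Product: 11 1-bromo-3-{(1R,2S,4S,5R,6S)-4,5-dimethoxy-1-[(4-methoxyphenyl)methoxy]-2,6-dimethyloct-7-en-1-yl}-2,5-dimethoxybenzene
Conditions: NaH, MeI, THF/DMF, 0 °C to rt
Reagents that add atoms: iodomethane, CI
Why: Williamson methylation of the only free hydroxyl installs the C11 methyl ether; nothing base-sensitive is present.

Step 10
Reactants: 11 dimethoxy alkene; 12 2-methylprop-2-enal
Product: 13 (2E,4S,5R,6S,8S,9R)-9-(3-bromo-2,5-dimethoxyphenyl)-5,6-dimethoxy-9-[(4-methoxyphenyl)methoxy]-2,4,8-trimethylnon-2-enal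
Conditions: RuCl2(H2IMes)(=CH-C6H4-2-O-i-Pr) (second-generation Hoveyda–Grubbs catalyst, 10 mol%), excess 12, CH2Cl2, 40 °C
Reagents that add atoms: none
Why: Olefin cross-metathesis of the terminal alkene with an electron-poor 1,1-disubstituted partner gives the thermodynamic E-trisubstituted enal (C7–C9) in one step.

Step 11
Reactants: 14 but-3-yn-2-ol
Product: 15 but-3-yn-2-yl methanesulfonate
Conditions: MsCl, Et3N, CH2Cl2, −78 to 0 °C
Reagents that add atoms: methanesulfonyl chloride, CS(=O)(=O)Cl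
Why: Sulfonylation at oxygen activates the propargylic alcohol without touching the stereocenter.

Step 12
Reactants: 15 but-3-yn-2-yl methanesulfonate
Product: 16 buta-1,2-dien-1-yl(tributyl)stannane
Conditions: Bu3SnH, LDA, THF, 0 °C; CuBr·SMe2, −78 °C; then 15
Reagents that add atoms: tributyltin hydride, CCCC[SnH](CCCC)CCCC
Why: Marshall anti-SN2' displacement of the propargylic mesylate by the stannylcuprate transfers central to axial chirality.

Step 13
Reactants: 13 enal; 16 allenylstannane, its enantiomer chosen for (3S,4R)-17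
Product: 17 (3S,4R,5E,7S,8R,9S,11S,12R)-12-(3-bromo-2,5-dimethoxyphenyl)-8,9-dimethoxy-12-[(4-methoxyphenyl)methoxy]-3,5,7,11-tetramethyldodec-5-en-1-yn-4-ol
Conditions: BF3·OEt2, CH2Cl2, −78 °C
Reagents that add atoms: none
Why: Marshall propargylation: BF3-promoted SE2' addition anti to tin through an open transition state gives the syn adduct, the chosen allene enantiomer fixing C6 as S and hence C7 as R.

Step 14
Reactants: 18 diethyl 2-methylpropanedioate
Product: 19 diethyl 2-(diiodomethyl)-2-methylpropanedioate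
Conditions: NaH, Et2O, reflux; then CHI3, reflux
Reagents that add atoms: iodoform, IC(I)I
Why: Alkylation of the malonate enolate with iodoform, a standard entry to 3-iodoacrylates.

Step 15
Reactants: 19 diethyl 2-(diiodomethyl)-2-methylpropanedioate
Product: 20 (E)-3-iodo-2-methylprop-2-enoic acid
Conditions: KOH, EtOH/H2O, reflux; then HCl (aq)
Reagents that add atoms: potassium hydroxide, [K+].[OH-]
Why: Saponification followed by decarboxylative elimination of iodide gives the E-iodoacrylic acid selectively.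

Step 16
Reactants: 20 (E)-3-iodo-2-methylprop-2-enoic acid
Product: 22 (E)-3-iodo-2-methylprop-2-enamide, via acid chloride 21 (not isolated)
Conditions: (COCl)2, DMF (cat.), CH2Cl2, 0 °C; then NH3 (aq), 0 °C
Reagents that add atoms: oxalyl chloride, ClC(=O)C(Cl)=O; ammonia, N
Why: Acyl chloride formation and ammonolysis give the primary amide that will supply the lactam nitrogen; the alkene geometry is untouched.

Step 17
Reactants: 17 homopropargylic alcohol; 22 (E)-3-iodo-2-methylprop-2-enamide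
Product: 23 (2E,6S,7R,8E,10S,11R,12S,14S,15R)-15-(3-bromo-2,5-dimethoxyphenyl)-7-hydroxy-11,12-dimethoxy-15-[(4-methoxyphenyl)methoxy]-2,6,8,10,14-pentamethylpentadeca-2,8-dien-4-ynamide
Conditions: Pd(PPh3)2Cl2 (5 mol%), CuI (10 mol%), Et3N, THF, rt
Reagents that add atoms: none
Why: Sonogashira coupling forms C3–C4 with retention of the 2E geometry; the vinyl iodide adds to zerovalent palladium far faster than the hindered, electron-rich aryl bromide.

Step 18
Reactants: 23 enyne amide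
Product: 24 (2E,4Z,6S,7R,8E,10S,11R,12S,14S,15R)-15-(3-bromo-2,5-dimethoxyphenyl)-7-hydroxy-11,12-dimethoxy-15-[(4-methoxyphenyl)methoxy]-2,6,8,10,14-pentamethylpentadeca-2,4,8-trienamide
Conditions: Zn(Cu/Ag), MeOH/H2O, 35 °C
Reagents that add atoms: none
Why: Boland cis-semi-reduction of the conjugated alkyne with activated zinc gives the 4Z alkene and leaves the aryl bromide and the other alkenes alone.

Step 19
Reactants: 24 seco bromo-dienamide
Product: 25 (4E,6Z,8S,9R,10E,12S,13R,14S,16S,17R)-9-hydroxy-13,14,20,22-tetramethoxy-17-[(4-methoxyphenyl)methoxy]-4,8,10,12,16-pentamethyl-2-azabicyclo[16.3.1]docosa-1(21),4,6,10,18(22),19-hexaen-3-one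
Conditions: CuI (50 mol%), N,N'-dimethylethylenediamine, K2CO3, toluene (5 mM), 100 °C
Reagents that add atoms: none
Why: Goldberg-type intramolecular N-arylation of the primary amide (monovalent copper/diamine), precedented for related ansamycin lactams, forms the aryl C20–N bond and the 19-membered ring; amide N–H reacts far faster than the secondary alcohol.

Step 20
Reactants: 25 macrolactam alcohol
Product: 27 (4E,6Z,8S,9R,10E,12S,13R,14S,16S,17R)-13,14,20,22-tetramethoxy-17-[(4-methoxyphenyl)methoxy]-4,8,10,12,16-pentamethyl-3-oxo-2-azabicyclo[16.3.1]docosa-1(21),4,6,10,18(22),19-hexaen-9-yl carbamate, via trichloroacetyl carbamate 26 (not isolated)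
Conditions: Cl3CC(O)NCO, CH2Cl2, 0 °C; then K2CO3, MeOH, rt
Reagents that add atoms: trichloroacetyl isocyanate, O=C=NC(=O)C(Cl)(Cl)Cl
Why: Addition of the only free hydroxyl (C7) to the acyl isocyanate and methanolysis of the trichloroacetyl group give the primary carbamate with retention at C7.

Step 21
Reactants: 27 protected carbamate
Product: 29 target hydroquinone, via quinone 28 (not isolated)
Conditions: (NH4)2Ce(NO3)6, MeCN/H2O, 0 °C; then Na2S2O4 (aq), EtOAc, rt, under argon
Reagents that add atoms: water, O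
Why: Oxidative demethylation of the para-dimethoxyarene by tetravalent cerium gives the quinone while the PMB ether is cleaved oxidatively in the same pot; dithionite then reduces the quinone to the hydroquinone without touching any stereocenter.

## Compound list

1 | 2-hydroxy-5-methoxybenzaldehyde | O=Cc1cc(OC)ccc1O | starting material
2 | 3-bromo-2-hydroxy-5-methoxybenzaldehyde | O=Cc1cc(OC)cc(Br)c1O | intermediate
3 | 3-bromo-2,5-dimethoxybenzaldehyde | O=Cc1cc(OC)cc(Br)c1OC | intermediate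
4 | (1R,2S)-1-(3-bromo-2,5-dimethoxyphenyl)-2-methylbut-3-en-1-ol | C=C[C@H](C)[C@@H](O)c1cc(OC)cc(Br)c1OC | intermediate
5 | 1-bromo-2,5-dimethoxy-3-{(1R,2S)-1-[(4-methoxyphenyl)methoxy]-2-methylbut-3-en-1-yl}benzene | C=C[C@H](C)[C@@H](OCc1ccc(OC)cc1)c1cc(OC)cc(Br)c1OC | intermediate
6 | (4S,5R)-5-(3-bromo-2,5-dimethoxyphenyl)-5-[(4-methoxyphenyl)methoxy]-4-methylpentanal | O=CCC[C@H](C)[C@@H](OCc1ccc(OC)cc1)c1cc(OC)cc(Br)c1OC | intermediate
7 | 3-chloroperoxybenzoic acid | OOC(=O)c1cccc(Cl)c1 | starting material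
8 | methyl 3-chloroperoxybenzoate | COOC(=O)c1cccc(Cl)c1 | intermediate
9 | (2S,4S,5R)-5-(3-bromo-2,5-dimethoxyphenyl)-2-methoxy-5-[(4-methoxyphenyl)methoxy]-4-methylpentanal | O=C[C@@H](OC)C[C@H](C)[C@@H](OCc1ccc(OC)cc1)c1cc(OC)cc(Br)c1OC | intermediate
10 | (3S,4R,5S,7S,8R)-8-(3-bromo-2,5-dimethoxyphenyl)-5-methoxy-8-[(4-methoxyphenyl)methoxy]-3,7-dimethyloct-1-en-4-ol | C=C[C@H](C)[C@@H](O)[C@@H](OC)C[C@H](C)[C@@H](OCc1ccc(OC)cc1)c1cc(OC)cc(Br)c1OC | intermediate
11 | 1-bromo-3-{(1R,2S,4S,5R,6S)-4,5-dimethoxy-1-[(4-methoxyphenyl)methoxy]-2,6-dimethyloct-7-en-1-yl}-2,5-dimethoxybenzene | C=C[C@H](C)[C@@H](OC)[C@@H](OC)C[C@H](C)[C@@H](OCc1ccc(OC)cc1)c1cc(OC)cc(Br)c1OC | intermediate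
12 | 2-methylprop-2-enal (methacrolein) | CC(=C)C=O | starting material
13 | (2E,4S,5R,6S,8S,9R)-9-(3-bromo-2,5-dimethoxyphenyl)-5,6-dimethoxy-9-[(4-methoxyphenyl)methoxy]-2,4,8-trimethylnon-2-enal | O=C/C(C)=C/[C@H](C)[C@@H](OC)[C@@H](OC)C[C@H](C)[C@@H](OCc1ccc(OC)cc1)c1cc(OC)cc(Br)c1OC | intermediate
14 | but-3-yn-2-ol (one enantiomer; 14–16 are written and drawn without stereodescriptors) | C#CC(C)O | starting material
15 | but-3-yn-2-yl methanesulfonate | C#CC(C)OS(C)(=O)=O | intermediate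
16 | buta-1,2-dien-1-yl(tributyl)stannane | [H]C([Sn](CCCC)(CCCC)CCCC)=C=C([H])C | intermediate
17 | (3S,4R,5E,7S,8R,9S,11S,12R)-12-(3-bromo-2,5-dimethoxyphenyl)-8,9-dimethoxy-12-[(4-methoxyphenyl)methoxy]-3,5,7,11-tetramethyldodec-5-en-1-yn-4-ol | C#C[C@H](C)[C@@H](O)/C(C)=C/[C@H](C)[C@@H](OC)[C@@H](OC)C[C@H](C)[C@@H](OCc1ccc(OC)cc1)c1cc(OC)cc(Br)c1OC | intermediate
18 | diethyl 2-methylpropanedioate | CCOC(=O)C(C)C(=O)OCC | starting material
19 | diethyl 2-(diiodomethyl)-2-methylpropanedioate | CCOC(=O)C(C)(C(I)I)C(=O)OCC | intermediate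
20 | (E)-3-iodo-2-methylprop-2-enoic acid | OC(=O)/C(C)=C/I | intermediate
21 | (E)-3-iodo-2-methylprop-2-enoyl chloride | ClC(=O)/C(C)=C/I | intermediate
22 | (E)-3-iodo-2-methylprop-2-enamide | NC(=O)/C(C)=C/I | intermediate
23 | (2E,6S,7R,8E,10S,11R,12S,14S,15R)-15-(3-bromo-2,5-dimethoxyphenyl)-7-hydroxy-11,12-dimethoxy-15-[(4-methoxyphenyl)methoxy]-2,6,8,10,14-pentamethylpentadeca-2,8-dien-4-ynamide | NC(=O)/C(C)=C/C#C[C@H](C)[C@@H](O)/C(C)=C/[C@H](C)[C@@H](OC)[C@@H](OC)C[C@H](C)[C@@H](OCc1ccc(OC)cc1)c1cc(OC)cc(Br)c1OC | intermediate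
24 | (2E,4Z,6S,7R,8E,10S,11R,12S,14S,15R)-15-(3-bromo-2,5-dimethoxyphenyl)-7-hydroxy-11,12-dimethoxy-15-[(4-methoxyphenyl)methoxy]-2,6,8,10,14-pentamethylpentadeca-2,4,8-trienamide | NC(=O)/C(C)=C/C=C\[C@H](C)[C@@H](O)/C(C)=C/[C@H](C)[C@@H](OC)[C@@H](OC)C[C@H](C)[C@@H](OCc1ccc(OC)cc1)c1cc(OC)cc(Br)c1OC | intermediate
25 | (4E,6Z,8S,9R,10E,12S,13R,14S,16S,17R)-9-hydroxy-13,14,20,22-tetramethoxy-17-[(4-methoxyphenyl)methoxy]-4,8,10,12,16-pentamethyl-2-azabicyclo[16.3.1]docosa-1(21),4,6,10,18(22),19-hexaen-3-one | CO[C@H]1[C@@H](OC)C[C@H](C)[C@@H](OCc2ccc(OC)cc2)c2cc(OC)cc(c2OC)NC(=O)/C(C)=C/C=C\[C@H](C)[C@@H](O)/C(C)=C/[C@@H]1C | intermediate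
26 | N-(trichloroacetyl)carbamate of 25 at the C7 oxygen | CO[C@H]1[C@@H](OC)C[C@H](C)[C@@H](OCc2ccc(OC)cc2)c2cc(OC)cc(c2OC)NC(=O)/C(C)=C/C=C\[C@H](C)[C@@H](OC(=O)NC(=O)C(Cl)(Cl)Cl)/C(C)=C/[C@@H]1C | intermediate
27 | (4E,6Z,8S,9R,10E,12S,13R,14S,16S,17R)-13,14,20,22-tetramethoxy-17-[(4-methoxyphenyl)methoxy]-4,8,10,12,16-pentamethyl-3-oxo-2-azabicyclo[16.3.1]docosa-1(21),4,6,10,18(22),19-hexaen-9-yl carbamate | CO[C@H]1[C@@H](OC)C[C@H](C)[C@@H](OCc2ccc(OC)cc2)c2cc(OC)cc(c2OC)NC(=O)/C(C)=C/C=C\[C@H](C)[C@@H](OC(N)=O)/C(C)=C/[C@@H]1C | intermediate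
28 | (4E,6Z,8S,9R,10E,12S,13R,14S,16S,17R)-17-hydroxy-13,14-dimethoxy-4,8,10,12,16-pentamethyl-3,20,22-trioxo-2-azabicyclo[16.3.1]docosa-1(21),4,6,10,18-pentaen-9-yl carbamate (quinone) | CO[C@H]1[C@@H](OC)C[C@H](C)[C@@H](O)C2=CC(=O)C=C(NC(=O)/C(C)=C/C=C\[C@H](C)[C@@H](OC(N)=O)/C(C)=C/[C@@H]1C)C2=O | intermediate
29 | (4E,6Z,8S,9R,10E,12S,13R,14S,16S,17R)-17,20,22-trihydroxy-13,14-dimethoxy-4,8,10,12,16-pentamethyl-3-oxo-2-azabicyclo[16.3.1]docosa-1(21),4,6,10,18(22),19-hexaen-9-yl carbamate | CO[C@H]1[C@@H](OC)C[C@H](C)[C@@H](O)c2cc(O)cc(c2O)NC(=O)/C(C)=C/C=C\[C@H](C)[C@@H](OC(N)=O)/C(C)=C/[C@@H]1C | target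

## Step count and risks

Total step count: 21 (15 on the main line, 6 for building blocks 8, 16 and 22).
Longest linear sequence: 15 steps (steps 1–5, 7–10, 13, 17–21).

The three steps most likely to fail:

**Step 7 (the proposed new α-methoxylation).** The perester may be too weak an electrophile for the enamine, may oxidise or acylate the amine catalyst, or the labile α-methoxy aldehyde may partly racemise. The fallback uses known chemistry and sets out from 6. Enamine-catalysed α-benzoyloxylation with dibenzoyl peroxide, (S)-2-(triphenylmethyl)pyrrolidine (10 mol%) and hydroquinone (10 mol%) in THF at 0 °C gives the (2S)-α-benzoyloxy aldehyde F1. The same (Z)-crotyl-B(Ipc)2 addition as in step 8 gives the benzoate alcohol F2 (any benzoyl migration is harmless). K2CO3 in MeOH removes the benzoate to give the diol F3. NaH and excess MeI methylate both hydroxyls, and the sequence comes back to the route at 11, one step longer than the main line.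

**Step 10 (cross-metathesis of an allylically branched alkene with methacrolein).** Slow turnover or homodimerisation is possible. The fallback sets out from 11. OsO4 (cat.), NaIO4 and 2,6-lutidine in dioxane/H2O cleave the vinyl group to the α-methyl aldehyde F4. Wittig olefination of the crude aldehyde with 2-(triphenylphosphoranylidene)propanal in toluene at 80 °C then gives the E-enal and comes back to the route at 13.

**Step 13 (BF3-promoted allenylstannane addition to a conjugated, polyether-bearing enal).** Low reactivity or an eroded syn ratio is possible. The fallback sets out from 13. A titanium-enolate aldol with (S)-4-benzyl-3-propanoyl-1,3-thiazolidine-2-thione (TiCl4, i-Pr2NEt, 1 equiv each, CH2Cl2, −78 °C; chelated, non-Evans syn mode) gives the syn aldol adduct F5 with C6 and C7 as required. Et3SiOTf and 2,6-lutidine give the triethylsilyl ether F6. DIBAL-H at −78 °C cleaves the auxiliary to give the aldehyde F7. Dimethyl (1-diazo-2-oxopropyl)phosphonate with K2CO3 in MeOH gives the alkyne silyl ether F8. Bu4NF in THF removes the silyl group and comes back to the route at 17.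

## Further compounds

F1 | step 7 | (2S,4S,5R)-5-(3-bromo-2,5-dimethoxyphenyl)-5-[(4-methoxyphenyl)methoxy]-4-methyl-1-oxopentan-2-yl benzoate | O=C[C@@H](OC(=O)c1ccccc1)C[C@H](C)[C@@H](OCc1ccc(OC)cc1)c1cc(OC)cc(Br)c1OC
F2 | step 7 | (3S,4R,5S,7S,8R)-8-(3-bromo-2,5-dimethoxyphenyl)-4-hydroxy-8-[(4-methoxyphenyl)methoxy]-3,7-dimethyloct-1-en-5-yl benzoate | C=C[C@H](C)[C@@H](O)[C@@H](OC(=O)c1ccccc1)C[C@H](C)[C@@H](OCc1ccc(OC)cc1)c1cc(OC)cc(Br)c1OC
F3 | step 7 | (3S,4R,5S,7S,8R)-8-(3-bromo-2,5-dimethoxyphenyl)-8-[(4-methoxyphenyl)methoxy]-3,7-dimethyloct-1-ene-4,5-diol | C=C[C@H](C)[C@@H](O)[C@@H](O)C[C@H](C)[C@@H](OCc1ccc(OC)cc1)c1cc(OC)cc(Br)c1OC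
F4 | step 10 | (2R,3R,4S,6S,7R)-7-(3-bromo-2,5-dimethoxyphenyl)-3,4-dimethoxy-7-[(4-methoxyphenyl)methoxy]-2,6-dimethylheptanal | O=C[C@H](C)[C@@H](OC)[C@@H](OC)C[C@H](C)[C@@H](OCc1ccc(OC)cc1)c1cc(OC)cc(Br)c1OC
F5 | step 13 | (S)-4-benzyl-3-[(2R,3R,4E,6S,7R,8S,10S,11R)-11-(3-bromo-2,5-dimethoxyphenyl)-3-hydroxy-7,8-dimethoxy-11-[(4-methoxyphenyl)methoxy]-2,4,6,10-tetramethylundec-4-enoyl]-1,3-thiazolidine-2-thione | S=C1SC[C@H](Cc2ccccc2)N1C(=O)[C@H](C)[C@@H](O)/C(C)=C/[C@H](C)[C@@H](OC)[C@@H](OC)C[C@H](C)[C@@H](OCc1ccc(OC)cc1)c1cc(OC)cc(Br)c1OC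
F6 | step 13 | triethylsilyl ether of F5 at the 3-hydroxyl | S=C1SC[C@H](Cc2ccccc2)N1C(=O)[C@H](C)[C@@H](O[Si](CC)(CC)CC)/C(C)=C/[C@H](C)[C@@H](OC)[C@@H](OC)C[C@H](C)[C@@H](OCc1ccc(OC)cc1)c1cc(OC)cc(Br)c1OC
F7 | step 13 | (2R,3R,4E,6S,7R,8S,10S,11R)-11-(3-bromo-2,5-dimethoxyphenyl)-7,8-dimethoxy-11-[(4-methoxyphenyl)methoxy]-2,4,6,10-tetramethyl-3-[(triethylsilyl)oxy]undec-4-enal | O=C[C@H](C)[C@@H](O[Si](CC)(CC)CC)/C(C)=C/[C@H](C)[C@@H](OC)[C@@H](OC)C[C@H](C)[C@@H](OCc1ccc(OC)cc1)c1cc(OC)cc(Br)c1OC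
F8 | step 13 | {[(3S,4R,5E,7S,8R,9S,11S,12R)-12-(3-bromo-2,5-dimethoxyphenyl)-8,9-dimethoxy-12-[(4-methoxyphenyl)methoxy]-3,5,7,11-tetramethyldodec-5-en-1-yn-4-yl]oxy}(triethyl)silane | C#C[C@H](C)[C@@H](O[Si](CC)(CC)CC)/C(C)=C/[C@H](C)[C@@H](OC)[C@@H](OC)C[C@H](C)[C@@H](OCc1ccc(OC)cc1)c1cc(OC)cc(Br)c1OC
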